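**Retrosynthetic overview**

1. Target 24 ⇐ 8‑hydroxy/15‑O‑TBS lactone 21 by late crotonylation and desilylation.
2. 21 ⇐ seco enal–allyl bromide 18: intramolecular Cr(II) allylation forms C6–C7 (ten‑membered carbocycle, sets C6 and C7), then lactonisation; the γ‑lactone is the last ring.
3. 18 ⇐ aldehyde 10: C8–O by L‑proline α‑aminoxylation, C11–C13 by Morita–Baylis–Hillman reaction and SN2′ bromination.
4. 10 ⇐ achiral 3‑silyloxyfuran 8 + acrolein: organocatalytic Mukaiyama–Michael addition sets C10 (first stereocentre) and unveils the 3(2H)‑furanone (first ring).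
5. 8 ⇐ 3‑bromo‑2‑methylfuran + Z‑vinyl iodide 2 (Negishi), then Br → OSiMe3. Ring order: furanone → carbocycle → lactone.

Assumption: germacrane numbering (C1–C15) is used for locants; 1, 3, 9, 16, 22 and bis(trimethylsilyl) peroxide are taken as catalogue chemicals; the enantiomer of the step‑4 catalyst that gives (R)‑10 is chosen by trial.

**Step 1**
Reactants: 1 4-[(tert-butyldimethylsilyl)oxy]but-2-yn-1-ol
Product: 2 (2Z)-4-[(tert-butyldimethylsilyl)oxy]-3-iodobut-2-en-1-ol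
Conditions: Red‑Al, THF, 0 °C → rt; then I2, −78 → 0 °C
Reagents that add atoms: iodine, II
Why: Hydroxyl‑directed trans‑hydroalumination of the propargylic alcohol puts aluminium on the distal alkyne carbon, and iodinolysis with retention gives the Z‑vinyl iodide with iodine (the future C3–C4 bond) cis to C6.

**Step 2**
Reactants: 3 3-bromo-2-methylfuran; 2 (2Z)-4-[(tert-butyldimethylsilyl)oxy]-3-iodobut-2-en-1-ol
Product: 6 (2Z)-3-(4-bromo-5-methylfuran-2-yl)-4-[(tert-butyldimethylsilyl)oxy]but-2-en-1-ol, via 5-lithiofuran 4 (not isolated), via furylzinc chloride 5 (not isolated)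
Conditions: 3, LDA, THF, −78 °C; ZnCl2, → 0 °C; then 2, Pd(PPh3)4 (5 mol%), rt
Reagents that add atoms: none
Why: LDA removes the only α‑hydrogen of the furan, and Negishi coupling of the derived zinc reagent proceeds with retention of alkene geometry; the vinyl iodide reacts far faster than the furyl C–Br bond and the arylzinc tolerates the free hydroxyl.

**Step 3**
Reactants: 6 (2Z)-3-(4-bromo-5-methylfuran-2-yl)-4-[(tert-butyldimethylsilyl)oxy]but-2-en-1-ol
Product: 8 5-{(2Z)-1-[(tert-butyldimethylsilyl)oxy]-4-[(trimethylsilyl)oxy]but-2-en-2-yl}-2-methyl-3-[(trimethylsilyl)oxy]furan, via dilithio species 7 (not isolated)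
Conditions: t‑BuLi (3.1 equiv), Et2O, −78 °C; TMSOOTMS, −78 → −20 °C; TMSCl, → rt; non‑aqueous work‑up, used crude
Reagents that add atoms: bis(trimethylsilyl) peroxide, C[Si](C)(C)OO[Si](C)(C)C; chlorotrimethylsilane, C[Si](C)(C)Cl
Why: Bromine–lithium exchange followed by electrophilic oxygenation of the furyllithium with the silyl peroxide gives the achiral O‑silyl 3‑hydroxyfuran directly, so no stereogenic furanone is formed before the asymmetric step; TMSCl caps the alkoxide.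

**Step 4**
Reactants: 8 5-{(2Z)-1-[(tert-butyldimethylsilyl)oxy]-4-[(trimethylsilyl)oxy]but-2-en-2-yl}-2-methyl-3-[(trimethylsilyl)oxy]furan; 9 acrolein
Product: 10 3-[(2R)-5-{(2Z)-1-[(tert-butyldimethylsilyl)oxy]-4-hydroxybut-2-en-2-yl}-2-methyl-3-oxo-2,3-dihydrofuran-2-yl]propanal
Conditions: cis-5-benzyl-2-tert-butyl-3-methylimidazolidin-4-one·2,4-dinitrobenzoic acid (20 mol%, enantiomer giving (R)-10), acrolein (3 equiv), CH2Cl2/H2O, −70 °C; then 1 M HCl, THF, 0 °C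
Reagents that add atoms: none
Why: Proposed new method: iminium‑catalysed Mukaiyama–Michael addition of a 2‑alkyl‑3‑silyloxyfuran through C2 to the acrolein iminium forms C9–C10, creates the oxygenated quaternary centre C10 and releases the 3(2H)‑furanone; because acrolein has no β‑substituent, the enantioselectivity rests only on which face of the planar silyloxyfuran meets the benzyl‑shielded E‑iminium in the open synclinal transition state, and the closest known reactions are the imidazolidinone‑catalysed Mukaiyama–Michael addition of 2‑silyloxyfurans to β‑substituted enals (γ‑quaternary butenolides) and Lewis‑acid Mukaiyama aldol reactions of 3‑silyloxyfurans at C2; the acidic work‑up removes the primary O–TMS group.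

**Step 5**
Reactants: 10 3-[(2R)-5-{(2Z)-1-[(tert-butyldimethylsilyl)oxy]-4-hydroxybut-2-en-2-yl}-2-methyl-3-oxo-2,3-dihydrofuran-2-yl]propanal
Product: 13 (2R)-5-{(2Z)-1-[(tert-butyldimethylsilyl)oxy]-4-hydroxybut-2-en-2-yl}-2-[(2R)-2,3-dihydroxypropyl]-2-methylfuran-3(2H)-one, via aminoxy aldehyde 11 (not isolated), via aminoxy diol 12 (not isolated)
Conditions: L‑proline (30 mol%), PhNO (slow addition), DMSO, rt; NaBH4, EtOH, 0 °C; CuSO4·5H2O (30 mol%), MeOH, 0 °C → rt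
Reagents that add atoms: nitrosobenzene, O=Nc1ccccc1
Why: Proline enamine α‑aminoxylation is catalyst‑controlled (L‑proline gives 8R irrespective of C10), brief borohydride reduction takes the aldehyde and spares the vinylogous‑ester ketone, and Cu(II) cleaves the N–O bond.

**Step 6**
Reactants: 13 (2R)-5-{(2Z)-1-[(tert-butyldimethylsilyl)oxy]-4-hydroxybut-2-en-2-yl}-2-[(2R)-2,3-dihydroxypropyl]-2-methylfuran-3(2H)-one
Product: 14 (2R)-2-{(2R)-2,3-bis[(triethylsilyl)oxy]propyl}-5-{(2Z)-1-[(tert-butyldimethylsilyl)oxy]-4-[(triethylsilyl)oxy]but-2-en-2-yl}-2-methylfuran-3(2H)-one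
Conditions: TESCl, imidazole, DMAP (cat.), DMF, 0 °C → rt
Reagents that add atoms: chlorotriethylsilane, CC[Si](Cl)(CC)CC
Why: Exhaustive silylation of the three hydroxyls; C8 is deliberately masked as a silyl ether, a poor leaving group next to the later allyl‑metal.

**Step 7**
Reactants: 14 (2R)-2-{(2R)-2,3-bis[(triethylsilyl)oxy]propyl}-5-{(2Z)-1-[(tert-butyldimethylsilyl)oxy]-4-[(triethylsilyl)oxy]but-2-en-2-yl}-2-methylfuran-3(2H)-one
Product: 15 (2R)-3-[(2R)-5-{(2Z)-1-[(tert-butyldimethylsilyl)oxy]-4-oxobut-2-en-2-yl}-2-methyl-3-oxo-2,3-dihydrofuran-2-yl]-2-[(triethylsilyl)oxy]propanal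
Conditions: (COCl)2, DMSO, CH2Cl2, −78 → −40 °C; Et3N, → 0 °C
Reagents that add atoms: none
Why: Under Swern conditions primary triethylsilyl ethers are converted directly into aldehydes while the secondary TES and the TBS ether survive, so the C6 enal and the C7 α‑silyloxy aldehyde are released in one operation.

**Step 8**
Reactants: 15 (2R)-3-[(2R)-5-{(2Z)-1-[(tert-butyldimethylsilyl)oxy]-4-oxobut-2-en-2-yl}-2-methyl-3-oxo-2,3-dihydrofuran-2-yl]-2-[(triethylsilyl)oxy]propanal; 16 methyl acrylate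
Product: 17 methyl (4R)-5-[(2R)-5-{(2Z)-1-[(tert-butyldimethylsilyl)oxy]-4-oxobut-2-en-2-yl}-2-methyl-3-oxo-2,3-dihydrofuran-2-yl]-3-hydroxy-2-methylidene-4-[(triethylsilyl)oxy]pentanoate (C3 epimers)
Conditions: methyl acrylate (10 equiv), DABCO (1 equiv), MeOH, rt, 48 h
Reagents that add atoms: none
Why: Morita–Baylis–Hillman reaction at the α‑silyloxy aliphatic aldehyde, which is far more electrophilic than the β,β‑disubstituted conjugated enal; the new carbinol centre is erased in step 9.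

**Step 9**
Reactants: 17 methyl (4R)-5-[(2R)-5-{(2Z)-1-[(tert-butyldimethylsilyl)oxy]-4-oxobut-2-en-2-yl}-2-methyl-3-oxo-2,3-dihydrofuran-2-yl]-3-hydroxy-2-methylidene-4-[(triethylsilyl)oxy]pentanoate (C3 epimers)
Product: 18 methyl (2Z,4R)-2-(bromomethyl)-5-[(2R)-5-{(2Z)-1-[(tert-butyldimethylsilyl)oxy]-4-oxobut-2-en-2-yl}-2-methyl-3-oxo-2,3-dihydrofuran-2-yl]-4-[(triethylsilyl)oxy]pent-2-enoate
Conditions: NBS, Me2S, CH2Cl2, 0 °C → rt
Reagents that add atoms: N-bromosuccinimide, O=C1CCC(=O)N1Br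
Why: Corey–Kim‑type activation of the allylic alcohol and SN2′ delivery of bromide gives the thermodynamically preferred (Z)‑2‑(bromomethyl)enoate under neutral conditions that spare the enal and silyl ethers.

**Step 10**
Reactants: 18 methyl (2Z,4R)-2-(bromomethyl)-5-[(2R)-5-{(2Z)-1-[(tert-butyldimethylsilyl)oxy]-4-oxobut-2-en-2-yl}-2-methyl-3-oxo-2,3-dihydrofuran-2-yl]-4-[(triethylsilyl)oxy]pent-2-enoate
Product: 21 (4Z,6S,7S,8R,10R)-15-[(tert-butyldimethylsilyl)oxy]-8-hydroxy-1-oxo-3,10-epoxygermacra-2,4,11(13)-trien-12,6-olide, via hydroxy ester 19 (not isolated), via triethylsilyl lactone 20 (not isolated)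
Conditions: CrCl2 (6 equiv), THF, rt, syringe pump (3 mM); p‑TsOH (cat.), CH2Cl2; then PPTS, MeOH, 0 °C → rt
Reagents that add atoms: none
Why: Intramolecular Nozaki–Hiyama (Barbier‑type) allylation, in which the allylchromium adds through C7 to the C6 enal in a chair‑like transition state inside the forming ten‑membered ring; the furanone‑bridged 4Z‑enal and attack anti to the C8–O bond are expected to give the 6,7‑trans, all‑syn O6/C11/O8 array (precedent: macrocyclic Barbier allylations to germacranolides), the silyl ether at C8 avoids the 1,4‑reductive elimination an ester would suffer, and lactonisation through the only free hydroxyl (O6) precedes TES removal.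

**Step 11**
Reactants: 21 (4Z,6S,7S,8R,10R)-15-[(tert-butyldimethylsilyl)oxy]-8-hydroxy-1-oxo-3,10-epoxygermacra-2,4,11(13)-trien-12,6-olide; 22 (E)-but-2-enoic anhydride
Product: 23 (4Z,6S,7S,8R,10R)-8-[(2E)-but-2-enoyloxy]-15-[(tert-butyldimethylsilyl)oxy]-1-oxo-3,10-epoxygermacra-2,4,11(13)-trien-12,6-olide
Conditions: DMAP (0.2 equiv), Et3N, CH2Cl2, 0 °C
Reagents that add atoms: none
Why: DMAP‑catalysed acylation of the only free hydroxyl with retention at C8; the mild anhydride conditions avoid deconjugation of the crotonyl group.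

**Step 12**
Reactants: 23 (4Z,6S,7S,8R,10R)-8-[(2E)-but-2-enoyloxy]-15-[(tert-butyldimethylsilyl)oxy]-1-oxo-3,10-epoxygermacra-2,4,11(13)-trien-12,6-olide
Product: 24 (4Z,6S,7S,8R,10R)-8-[(2E)-but-2-enoyloxy]-15-hydroxy-1-oxo-3,10-epoxygermacra-2,4,11(13)-trien-12,6-olide (CNP0225232.1)
Conditions: HF·pyridine, pyridine/THF, 0 °C
Reagents that add atoms: none
Why: Buffered fluoride cleaves the primary allylic TBS ether without touching the α‑methylene lactone, the crotonate or the furanone.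

**Compound list**

1 | 4-[(tert-butyldimethylsilyl)oxy]but-2-yn-1-ol | OCC#CCO[Si](C)(C)C(C)(C)C | starting material
2 | (2Z)-4-[(tert-butyldimethylsilyl)oxy]-3-iodobut-2-en-1-ol | OC/C=C(\I)CO[Si](C)(C)C(C)(C)C | intermediate
3 | 3-bromo-2-methylfuran | Cc1occc1Br | starting material
4 | (4-bromo-5-methylfuran-2-yl)lithium | [Li]c1cc(Br)c(C)o1 | intermediate
5 | (4-bromo-5-methylfuran-2-yl)zinc chloride | Cl[Zn]c1cc(Br)c(C)o1 | intermediate
6 | (2Z)-3-(4-bromo-5-methylfuran-2-yl)-4-[(tert-butyldimethylsilyl)oxy]but-2-en-1-ol | OC/C=C(/CO[Si](C)(C)C(C)(C)C)c1cc(Br)c(C)o1 | intermediate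
7 | lithium (2Z)-4-[(tert-butyldimethylsilyl)oxy]-3-(4-lithio-5-methylfuran-2-yl)but-2-en-1-olate | [Li]OC/C=C(/CO[Si](C)(C)C(C)(C)C)c1cc([Li])c(C)o1 | intermediate
8 | 5-{(2Z)-1-[(tert-butyldimethylsilyl)oxy]-4-[(trimethylsilyl)oxy]but-2-en-2-yl}-2-methyl-3-[(trimethylsilyl)oxy]furan | C[Si](C)(C)OC/C=C(/CO[Si](C)(C)C(C)(C)C)c1cc(O[Si](C)(C)C)c(C)o1 | intermediate
9 | acrolein (prop-2-enal) | C=CC=O | starting material
10 | 3-[(2R)-5-{(2Z)-1-[(tert-butyldimethylsilyl)oxy]-4-hydroxybut-2-en-2-yl}-2-methyl-3-oxo-2,3-dihydrofuran-2-yl]propanal | OC/C=C(/CO[Si](C)(C)C(C)(C)C)C1=CC(=O)[C@@](C)(CCC=O)O1 | intermediate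
11 | (2R)-3-[(2R)-5-{(2Z)-1-[(tert-butyldimethylsilyl)oxy]-4-hydroxybut-2-en-2-yl}-2-methyl-3-oxo-2,3-dihydrofuran-2-yl]-2-[(phenylamino)oxy]propanal | OC/C=C(/CO[Si](C)(C)C(C)(C)C)C1=CC(=O)[C@@](C)(C[C@@H](ONc2ccccc2)C=O)O1 | intermediate
12 | (2R)-5-{(2Z)-1-[(tert-butyldimethylsilyl)oxy]-4-hydroxybut-2-en-2-yl}-2-{(2R)-3-hydroxy-2-[(phenylamino)oxy]propyl}-2-methylfuran-3(2H)-one | OC/C=C(/CO[Si](C)(C)C(C)(C)C)C1=CC(=O)[C@@](C)(C[C@@H](ONc2ccccc2)CO)O1 | intermediate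
13 | (2R)-5-{(2Z)-1-[(tert-butyldimethylsilyl)oxy]-4-hydroxybut-2-en-2-yl}-2-[(2R)-2,3-dihydroxypropyl]-2-methylfuran-3(2H)-one | OC/C=C(/CO[Si](C)(C)C(C)(C)C)C1=CC(=O)[C@@](C)(C[C@@H](O)CO)O1 | intermediate
14 | (2R)-2-{(2R)-2,3-bis[(triethylsilyl)oxy]propyl}-5-{(2Z)-1-[(tert-butyldimethylsilyl)oxy]-4-[(triethylsilyl)oxy]but-2-en-2-yl}-2-methylfuran-3(2H)-one | CC[Si](CC)(CC)OC/C=C(/CO[Si](C)(C)C(C)(C)C)C1=CC(=O)[C@@](C)(C[C@@H](O[Si](CC)(CC)CC)CO[Si](CC)(CC)CC)O1 | intermediate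
15 | (2R)-3-[(2R)-5-{(2Z)-1-[(tert-butyldimethylsilyl)oxy]-4-oxobut-2-en-2-yl}-2-methyl-3-oxo-2,3-dihydrofuran-2-yl]-2-[(triethylsilyl)oxy]propanal | O=C/C=C(/CO[Si](C)(C)C(C)(C)C)C1=CC(=O)[C@@](C)(C[C@@H](O[Si](CC)(CC)CC)C=O)O1 | intermediate
16 | methyl acrylate | C=CC(=O)OC | starting material
17 | methyl (4R)-5-[(2R)-5-{(2Z)-1-[(tert-butyldimethylsilyl)oxy]-4-oxobut-2-en-2-yl}-2-methyl-3-oxo-2,3-dihydrofuran-2-yl]-3-hydroxy-2-methylidene-4-[(triethylsilyl)oxy]pentanoate (C3 epimers) | O=C/C=C(/CO[Si](C)(C)C(C)(C)C)C1=CC(=O)[C@@](C)(C[C@@H](O[Si](CC)(CC)CC)C(O)C(=C)C(=O)OC)O1 | intermediate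
18 | methyl (2Z,4R)-2-(bromomethyl)-5-[(2R)-5-{(2Z)-1-[(tert-butyldimethylsilyl)oxy]-4-oxobut-2-en-2-yl}-2-methyl-3-oxo-2,3-dihydrofuran-2-yl]-4-[(triethylsilyl)oxy]pent-2-enoate | O=C/C=C(/CO[Si](C)(C)C(C)(C)C)C1=CC(=O)[C@@](C)(C[C@@H](O[Si](CC)(CC)CC)/C=C(\CBr)C(=O)OC)O1 | intermediate
19 | methyl (4Z,6S,7R,8R,10R)-15-[(tert-butyldimethylsilyl)oxy]-6-hydroxy-1-oxo-8-[(triethylsilyl)oxy]-3,10-epoxygermacra-2,4,11(13)-trien-12-oate (same spatial arrangement as 21; the C7 label is R because of the O-silyl group) | O[C@H]1/C=C(/CO[Si](C)(C)C(C)(C)C)C2=CC(=O)[C@@](C)(C[C@@H](O[Si](CC)(CC)CC)[C@@H]1C(=C)C(=O)OC)O2 | intermediate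
20 | (4Z,6S,7R,8R,10R)-15-[(tert-butyldimethylsilyl)oxy]-1-oxo-8-[(triethylsilyl)oxy]-3,10-epoxygermacra-2,4,11(13)-trien-12,6-olide (same spatial arrangement as 21) | C=C1C(=O)O[C@H]2/C=C(/CO[Si](C)(C)C(C)(C)C)C3=CC(=O)[C@@](C)(C[C@@H](O[Si](CC)(CC)CC)[C@H]12)O3 | intermediate
21 | (4Z,6S,7S,8R,10R)-15-[(tert-butyldimethylsilyl)oxy]-8-hydroxy-1-oxo-3,10-epoxygermacra-2,4,11(13)-trien-12,6-olide | C=C1C(=O)O[C@H]2/C=C(/CO[Si](C)(C)C(C)(C)C)C3=CC(=O)[C@@](C)(C[C@@H](O)[C@H]12)O3 | intermediate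
22 | (E)-but-2-enoic anhydride (crotonic anhydride) | C/C=C/C(=O)OC(=O)/C=C/C | starting material
23 | (4Z,6S,7S,8R,10R)-8-[(2E)-but-2-enoyloxy]-15-[(tert-butyldimethylsilyl)oxy]-1-oxo-3,10-epoxygermacra-2,4,11(13)-trien-12,6-olide | C=C1C(=O)O[C@H]2/C=C(/CO[Si](C)(C)C(C)(C)C)C3=CC(=O)[C@@](C)(C[C@@H](OC(=O)/C=C/C)[C@H]12)O3 | intermediate
24 | (4Z,6S,7S,8R,10R)-8-[(2E)-but-2-enoyloxy]-15-hydroxy-1-oxo-3,10-epoxygermacra-2,4,11(13)-trien-12,6-olide (CNP0225232.1) | C=C1C(=O)O[C@H]2/C=C(/CO)C3=CC(=O)[C@@](C)(C[C@@H](OC(=O)/C=C/C)[C@H]12)O3 | target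

**Step count and risks**

Total step count: 12. Longest linear sequence: 12 steps (1 → 24); 3, 9, 16 and 22 enter as purchased reagents.

The three steps most likely to fail:

Step 4 (the proposed new Mukaiyama–Michael reaction) may give low ee, since only the face of the furan is discriminated, or alkylation at the ring CH instead of C2. The fallback uses known chemistry and sets out from 8. MeLi (THF, 0 °C) cleaves the enol silane, and allyl chloroformate traps the furanolate as allyl 5-{(2Z)-1-[(tert-butyldimethylsilyl)oxy]-4-[(trimethylsilyl)oxy]but-2-en-2-yl}-2-methylfuran-3-yl carbonate F1. Palladium‑catalysed decarboxylative asymmetric allylic alkylation (Pd2(dba)3, (R)-t-Bu-PHOX, THF, 25 °C), a reaction known for enol carbonates of cyclic α‑oxygenated ketones, then gives (2R)-2-allyl-5-{(2Z)-1-[(tert-butyldimethylsilyl)oxy]-4-[(trimethylsilyl)oxy]but-2-en-2-yl}-2-methylfuran-3(2H)-one F2. Aldehyde‑selective nitrite‑modified Wacker oxidation of the terminal alkene (PdCl2(PhCN)2, CuCl2, AgNO2, O2, t-BuOH/MeNO2) with dilute‑acid work‑up, which removes the TMS ether, returns to the route at 10.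

Step 10 (macrocyclising allylation) may give oligomers or the wrong C6/C7 diastereomer. The fallback sets out from 17 and skips step 9. Acetylation (Ac2O, DMAP, pyridine) gives the Morita–Baylis–Hillman acetate methyl (4R)-3-acetoxy-5-[(2R)-5-{(2Z)-1-[(tert-butyldimethylsilyl)oxy]-4-oxobut-2-en-2-yl}-2-methyl-3-oxo-2,3-dihydrofuran-2-yl]-2-methylidene-4-[(triethylsilyl)oxy]pentanoate F3. Palladium(0)/indium(I) umpolung (Pd(PPh3)4, InI, THF, high dilution) turns its π‑allyl complex into a softer allylindium that adds to the enal through a different, more ordered transition state. This comes back to the route at 19, which is lactonised and desilylated to 21 as in step 10.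

Step 3 (oxygenation of the 3‑furyllithium) may suffer from competing C‑silylation or ring opening. The fallback sets out from 6. Miyaura borylation (B2pin2, PdCl2(dppf), KOAc, dioxane, 80 °C) gives the pinacol boronate (2Z)-4-[(tert-butyldimethylsilyl)oxy]-3-[5-methyl-4-(4,4,5,5-tetramethyl-1,3,2-dioxaborolan-2-yl)furan-2-yl]but-2-en-1-ol F4. Oxidation (NaBO3·4H2O, THF/H2O) gives the furanone 5-{(2Z)-1-[(tert-butyldimethylsilyl)oxy]-4-hydroxybut-2-en-2-yl}-2-methylfuran-3(2H)-one F5, a stereolabile racemate at C2. Soft enolisation and silylation (TMSOTf, Et3N, CH2Cl2, 0 °C) returns the achiral silyloxyfuran 8.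

**Further compounds**

F1 | step 4 | allyl 5-{(2Z)-1-[(tert-butyldimethylsilyl)oxy]-4-[(trimethylsilyl)oxy]but-2-en-2-yl}-2-methylfuran-3-yl carbonate | C[Si](C)(C)OC/C=C(/CO[Si](C)(C)C(C)(C)C)c1cc(OC(=O)OCC=C)c(C)o1
F2 | step 4 | (2R)-2-allyl-5-{(2Z)-1-[(tert-butyldimethylsilyl)oxy]-4-[(trimethylsilyl)oxy]but-2-en-2-yl}-2-methylfuran-3(2H)-one | C[Si](C)(C)OC/C=C(/CO[Si](C)(C)C(C)(C)C)C1=CC(=O)[C@@](C)(CC=C)O1
F3 | step 10 | methyl (4R)-3-acetoxy-5-[(2R)-5-{(2Z)-1-[(tert-butyldimethylsilyl)oxy]-4-oxobut-2-en-2-yl}-2-methyl-3-oxo-2,3-dihydrofuran-2-yl]-2-methylidene-4-[(triethylsilyl)oxy]pentanoate (C3 epimers) | O=C/C=C(/CO[Si](C)(C)C(C)(C)C)C1=CC(=O)[C@@](C)(C[C@@H](O[Si](CC)(CC)CC)C(OC(C)=O)C(=C)C(=O)OC)O1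
F4 | step 3 | (2Z)-4-[(tert-butyldimethylsilyl)oxy]-3-[5-methyl-4-(4,4,5,5-tetramethyl-1,3,2-dioxaborolan-2-yl)furan-2-yl]but-2-en-1-ol | OC/C=C(/CO[Si](C)(C)C(C)(C)C)c1cc(B2OC(C)(C)C(C)(C)O2)c(C)o1
F5 | step 3 | 5-{(2Z)-1-[(tert-butyldimethylsilyl)oxy]-4-hydroxybut-2-en-2-yl}-2-methylfuran-3(2H)-one (racemic at C2) | OC/C=C(/CO[Si](C)(C)C(C)(C)C)C1=CC(=O)C(C)O1
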